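**Retrosynthetic overview**

1. The target comes from O-debenzylation of its bis-benzyl ether, which comes from hydroboration–oxidation of a 2,5-diaryl-3,4-dimethyl-4,5-dihydrofuran: H (to C2) and OH (to C3) add syn to the C2=C3 bond from the face opposite the cis C4-methyl/C5-aryl pair, so all four carbon substituents end cis and the OH trans.
2. The dihydrofuran comes from Suzuki–Miyaura arylation at C2 of a cyclic ketene acetal phosphate, made by 1,4-reduction/O-phosphorylation of a 4,5-cis α-methylene-γ-lactone (its exo-methylene carbon becomes the C3 methyl).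
3. The lactone comes from the key step: chiral-acid-controlled addition of a 2-(methoxycarbonyl)crotylboronate to O-benzylvanillin with lactonisation, which makes C4–C5 and O1–C2, sets C4 and C5, and closes the oxolane ring.
4. Feature used: in the oxolane ring the string O1–C5(H)(aryl)–C4(H)(CH3)–C3(one-carbon branch)–C2(bound to O1) is the retron of an aldehyde 2-(alkoxycarbonyl)crotylboration–lactonisation (O1 and C5 from the aldehyde; C4, C3, the C3-methyl carbon and C2 from the boronate), and C2/C3 can then be generated from a C2=C3 bond with only one open face.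
5. Ring order: both benzene rings are bought; the oxolane is the only ring made (step 2) and is carried on as lactone, then dihydrofuran, then oxolane.

Key step: step 2

Remark: ring atoms are numbered as in the target oxolane in all intermediates (O1; C2 aryl/H; C3 methyl/OH; C4 methyl/H; C5 aryl/H); systematic names use their own locants. The target has the two aryl and two methyl groups all cis and the C3–OH trans to them.
Remark: (R)-TRIP is assumed to direct the allyl unit to the Re face of the aryl aldehyde, as it does with simple allyl- and crotylboronic esters; if the ester-bearing boronate responds with the opposite sense, the (S)-acid is used.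

**Route**

Step 1
Reactants: 1 methyl prop-2-ynoate; 2 2-(iodomethyl)-4,4,5,5-tetramethyl-1,3,2-dioxaborolane
Product: 4 methyl (2E)-2-[(4,4,5,5-tetramethyl-1,3,2-dioxaborolan-2-yl)methyl]but-2-enoate, via vinylcopper intermediate 3 (not isolated)
Conditions: MeMgBr, CuBr·SMe2 (1 equiv each), THF, −78 °C; then 2, HMPA, −78 to 0 °C
Reagents that add atoms: methylmagnesium bromide, C[Mg]Br
Why: syn-carbocupration of the ynoate places CH3 and copper cis on the new alkene, and alkylation of the α-cuprio acrylate (configurationally stable at low temperature) by the iodomethylboronate with retention should leave the methyl group cis to CH2B (carbocupration with electrophilic trapping).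

Step 2
Reactants: 4 methyl (2E)-2-[(4,4,5,5-tetramethyl-1,3,2-dioxaborolan-2-yl)methyl]but-2-enoate; 5 4-(benzyloxy)-3-methoxybenzaldehyde
Product: 7 (4S,5R)-5-[4-(benzyloxy)-3-methoxyphenyl]-4-methyl-3-methylideneoxolan-2-one, via O-boryl hydroxy ester 6 (not isolated)
Conditions: (R)-TRIP [(R)-3,3'-bis(2,4,6-triisopropylphenyl)-1,1'-binaphthyl-2,2'-diyl hydrogen phosphate] (10 mol%), toluene, 4 Å MS, 0 °C to rt; then pyridinium p-toluenesulfonate (cat.), 40 °C
Reagents that add atoms: none
Why: The chiral phosphoric acid binds a pinacolate oxygen of 4 (P–OH) and the formyl hydrogen of 5 (P=O), so the γ-carbon of the boronate adds to the aldehyde through a closed six-membered chair transition state with allylic transposition to give borate 6, and the benzylic oxygen then displaces methoxide at the ester carbonyl (5-exo-trig acyl substitution, O1–C2) to close the oxolane ring as its α-methylene lactone. The closest known reaction types are the chiral-phosphoric-acid-catalysed allyl- and crotylboration of aryl aldehydes with pinacol boronates and the acid-promoted 2-(alkoxycarbonyl)allylboration–lactonisation of aldehydes to α-methylene-γ-butyrolactones. C5 is set by the catalyst (Re-face addition expected for the (R)-acid), and C4 by the geometry of 4: the methyl group cis to CH2B sits axial in the chair, which should give the syn adduct and hence the cis C4-methyl/C5-aryl lactone. The step needs γ-regioselectivity, which the cyclic transition state enforces, and it needs the cis lactone to survive: closure by acyl substitution leaves the C5–O bond intact, and only a weak acid is used so that the electron-rich benzylic C5–O bond does not ionise. Enantiofacial control depends on the catalysed pathway outrunning the slow thermal background reaction of the ester-deactivated boronate.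

Step 3
Reactants: 7 (4S,5R)-5-[4-(benzyloxy)-3-methoxyphenyl]-4-methyl-3-methylideneoxolan-2-one
Product: 9 (2R,3S)-2-[4-(benzyloxy)-3-methoxyphenyl]-3,4-dimethyl-2,3-dihydrofuran-5-yl diphenyl phosphate, via lithium enolate 8 (not isolated)
Conditions: LiBH(s-Bu)3 (L-Selectride), THF, −78 °C; then ClP(O)(OPh)2, HMPA, −78 to 0 °C
Reagents that add atoms: diphenyl chlorophosphate, O=P(Cl)(Oc1ccccc1)Oc1ccccc1
Why: conjugate hydride addition to the exo-methylene lactone turns the methylene into the C3 methyl and gives the lactone enolate regiospecifically, which is O-phosphorylated to the cyclic ketene acetal phosphate without touching C4 or C5 (1,4-reduction with enolate trapping).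

Step 4
Reactants: 9 (2R,3S)-2-[4-(benzyloxy)-3-methoxyphenyl]-3,4-dimethyl-2,3-dihydrofuran-5-yl diphenyl phosphate; 10 [4-(benzyloxy)-3-methoxyphenyl]boronic acid
Product: 11 (2R,3S)-2,5-bis[4-(benzyloxy)-3-methoxyphenyl]-3,4-dimethyl-2,3-dihydrofuran
Conditions: Pd(PPh3)4 (5 mol%), aq Na2CO3, DME, 60 °C
Reagents that add atoms: none
Why: Suzuki–Miyaura coupling of a lactone-derived ketene acetal phosphate forms the C2–aryl bond under basic, non-ionising conditions, so the acid-labile cis C4/C5 array and the new enol ether should survive.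

Step 5
Reactants: 11 (2R,3S)-2,5-bis[4-(benzyloxy)-3-methoxyphenyl]-3,4-dimethyl-2,3-dihydrofuran
Product: 13 (2R,3S,4R,5R)-2,5-bis[4-(benzyloxy)-3-methoxyphenyl]-3,4-dimethyloxolan-3-ol, via tertiary alkylborane 12 (not isolated)
Conditions: BH3·THF, THF, 0 °C to rt; then aq NaOH, H2O2, 0 °C
Reagents that add atoms: hydrogen peroxide, OO
Why: hydroboration–oxidation adds H–B syn across the enol ether C2=C3 with boron at C3 (β to the ring oxygen, remote from the aryl group) from the face anti to the cis C4-methyl and C5-aryl groups, and C–B to C–O oxidation with retention then leaves H(C2) and OH(C3) trans to all four carbon substituents.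

Step 6
Reactants: 13 (2R,3S,4R,5R)-2,5-bis[4-(benzyloxy)-3-methoxyphenyl]-3,4-dimethyloxolan-3-ol
Product: 14 (2R,3S,4R,5R)-2,5-bis(4-hydroxy-3-methoxyphenyl)-3,4-dimethyloxolan-3-ol
Conditions: H2 (1 atm), Pd/C (10 wt%), EtOAc, rt
Reagents that add atoms: none
Why: hydrogenolysis of the two aryl benzyl ethers under neutral conditions touches no stereocenter and avoids the acid or base that could open the cis bis-benzylic ether ring, whose hindered secondary C–O bonds should cleave far more slowly than the primary O-benzyl groups.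

**Compound list**

1 | methyl prop-2-ynoate (methyl propiolate) | C#CC(=O)OC | starting material
2 | 2-(iodomethyl)-4,4,5,5-tetramethyl-1,3,2-dioxaborolane | ICB1OC(C)(C)C(C)(C)O1 | starting material
3 | methyl (2Z)-2-cupriobut-2-enoate (CH3 cis to Cu) | C/C=C(\[Cu])C(=O)OC | intermediate (not isolated)
4 | methyl (2E)-2-[(4,4,5,5-tetramethyl-1,3,2-dioxaborolan-2-yl)methyl]but-2-enoate (CH3 cis to CH2B) | C/C=C(\CB1OC(C)(C)C(C)(C)O1)C(=O)OC | intermediate
5 | 4-(benzyloxy)-3-methoxybenzaldehyde | COc1cc(C=O)ccc1OCc1ccccc1 | starting material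
6 | methyl (3S,4R)-4-[4-(benzyloxy)-3-methoxyphenyl]-3-methyl-2-methylidene-4-[(4,4,5,5-tetramethyl-1,3,2-dioxaborolan-2-yl)oxy]butanoate | COC(=O)C(=C)[C@H](C)[C@@H](OB1OC(C)(C)C(C)(C)O1)c1ccc(OCc2ccccc2)c(OC)c1 | intermediate (not isolated)
7 | (4S,5R)-5-[4-(benzyloxy)-3-methoxyphenyl]-4-methyl-3-methylideneoxolan-2-one (methyl and aryl cis) | C=C1[C@H](C)[C@H](c2ccc(OCc3ccccc3)c(OC)c2)OC1=O | intermediate
8 | lithium (2R,3S)-2-[4-(benzyloxy)-3-methoxyphenyl]-3,4-dimethyl-2,3-dihydrofuran-5-olate | [Li+].[O-]C1=C(C)[C@H](C)[C@H](c2ccc(OCc3ccccc3)c(OC)c2)O1 | intermediate (not isolated)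
9 | (2R,3S)-2-[4-(benzyloxy)-3-methoxyphenyl]-3,4-dimethyl-2,3-dihydrofuran-5-yl diphenyl phosphate | O=P(OC1=C(C)[C@H](C)[C@H](c2ccc(OCc3ccccc3)c(OC)c2)O1)(Oc1ccccc1)Oc1ccccc1 | intermediate
10 | [4-(benzyloxy)-3-methoxyphenyl]boronic acid | OB(O)c1ccc(OCc2ccccc2)c(OC)c1 | starting material
11 | (2R,3S)-2,5-bis[4-(benzyloxy)-3-methoxyphenyl]-3,4-dimethyl-2,3-dihydrofuran (sp3 methyl and aryl cis) | COc1cc(C2=C(C)[C@H](C)[C@H](c3ccc(OCc4ccccc4)c(OC)c3)O2)ccc1OCc1ccccc1 | intermediate
12 | [(2S,3R,4S,5R)-2,5-bis[4-(benzyloxy)-3-methoxyphenyl]-3,4-dimethyloxolan-3-yl]borane (boron trans to the four carbon substituents) | COc1cc([C@H]2O[C@@H](c3ccc(OCc4ccccc4)c(OC)c3)[C@@H](C)[C@]2(C)[BH2])ccc1OCc1ccccc1 | intermediate (not isolated)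
13 | (2R,3S,4R,5R)-2,5-bis[4-(benzyloxy)-3-methoxyphenyl]-3,4-dimethyloxolan-3-ol | COc1cc([C@H]2O[C@@H](c3ccc(OCc4ccccc4)c(OC)c3)[C@@H](C)[C@]2(C)O)ccc1OCc1ccccc1 | intermediate
14 | (2R,3S,4R,5R)-2,5-bis(4-hydroxy-3-methoxyphenyl)-3,4-dimethyloxolan-3-ol | COc1cc([C@H]2O[C@@H](c3ccc(O)c(OC)c3)[C@@H](C)[C@]2(C)O)ccc1O | target

**Step count and risks**

Total step count: 6. Longest linear sequence: 6 steps (1 → 4 → 7 → 9 → 11 → 13 → 14).

Steps most likely to fail:

1. Step 2 (key step). The ester-deactivated boronate may add too slowly to the electron-rich aldehyde under the chiral acid, so that the uncatalysed background reaction erodes enantiofacial control; ionisation at the benzylic C5–O bond during lactonisation could also scramble the cis C4/C5 relationship. Fallback, setting out from 5: (R)-TRIP-catalysed crotylboration with (Z)-crotylboronic acid pinacol ester (toluene, −30 °C) should give the syn alcohol (1R,2S)-1-[4-(benzyloxy)-3-methoxyphenyl]-2-methylbut-3-en-1-ol F1. Hydroformylation with Rh(acac)(CO)2 and a catalytic, reversibly alcohol-bound phosphinite directing ligand (CO/H2) places the formyl group on the internal alkene carbon, so the former CH2 terminus becomes the C3 methyl and the aldehyde closes to the lactol (4S,5R)-5-[4-(benzyloxy)-3-methoxyphenyl]-3,4-dimethyloxolan-2-ol F2. Oxidation (TEMPO, PhI(OAc)2) gives (4S,5R)-5-[4-(benzyloxy)-3-methoxyphenyl]-3,4-dimethyloxolan-2-one F3, and enolisation with KN(SiMe3)2 and O-phosphorylation with ClP(O)(OPh)2 (THF/HMPA, −78 °C) comes back to the route at 9.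

2. Step 4. The five-membered ketene acetal phosphate may hydrolyse back to the lactone under the aqueous base, or oxidative addition at the hindered, electron-rich enol C–O bond may be too slow. Fallback, setting out from 7: LiBH(s-Bu)3 followed by a proton quench gives (4S,5R)-5-[4-(benzyloxy)-3-methoxyphenyl]-3,4-dimethyloxolan-2-one F4. Addition of the aryllithium made from 1-(benzyloxy)-4-bromo-2-methoxybenzene and n-BuLi (THF, −78 °C) gives the lactol (4S,5R)-2,5-bis[4-(benzyloxy)-3-methoxyphenyl]-3,4-dimethyloxolan-2-ol F5, and mild dehydration ((CF3CO)2O, Et3N, 0 °C) towards the only available β-hydrogen at C3 comes back to the route at 11.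

3. Step 5. Hydroboration of the hindered tetrasubstituted enol ether may be slow, may leak to the other face, or the tertiary β-alkoxy borane may eliminate before oxidation. Fallback, setting out from 11: dihydroxylation (OsO4 cat., N-methylmorpholine N-oxide) from the same open face gives the hemiketal diol (2R,3S,4R,5R)-2,5-bis[4-(benzyloxy)-3-methoxyphenyl]-3,4-dimethyloxolane-2,3-diol F6. Ionic reduction (Et3SiH, BF3·OEt2, CH2Cl2, −78 °C) of the C2 oxocarbenium ion, with hydride entering cis to the C3 oxygen and trans to the C3 methyl, comes back to the route at 13.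

Further compounds
F1 | step 2 | (1R,2S)-1-[4-(benzyloxy)-3-methoxyphenyl]-2-methylbut-3-en-1-ol | C=C[C@H](C)[C@@H](O)c1ccc(OCc2ccccc2)c(OC)c1
F2 | step 2 | (4S,5R)-5-[4-(benzyloxy)-3-methoxyphenyl]-3,4-dimethyloxolan-2-ol (mixture at C2 and C3) | OC1C(C)[C@H](C)[C@H](c2ccc(OCc3ccccc3)c(OC)c2)O1
F3 | step 2 | (4S,5R)-5-[4-(benzyloxy)-3-methoxyphenyl]-3,4-dimethyloxolan-2-one (mixture at C3) | O=C1C(C)[C@H](C)[C@H](c2ccc(OCc3ccccc3)c(OC)c2)O1
F4 | step 4 | (4S,5R)-5-[4-(benzyloxy)-3-methoxyphenyl]-3,4-dimethyloxolan-2-one (mixture at C3) | O=C1C(C)[C@H](C)[C@H](c2ccc(OCc3ccccc3)c(OC)c2)O1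
F5 | step 4 | (4S,5R)-2,5-bis[4-(benzyloxy)-3-methoxyphenyl]-3,4-dimethyloxolan-2-ol (mixture at C2 and C3) | OC1(c2ccc(OCc3ccccc3)c(OC)c2)C(C)[C@H](C)[C@H](c2ccc(OCc3ccccc3)c(OC)c2)O1
F6 | step 5 | (2R,3S,4R,5R)-2,5-bis[4-(benzyloxy)-3-methoxyphenyl]-3,4-dimethyloxolane-2,3-diol | COc1cc([C@@]2(O)O[C@@H](c3ccc(OCc4ccccc4)c(OC)c3)[C@@H](C)[C@]2(C)O)ccc1OCc1ccccc1
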